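**Retrosynthetic overview**
- The target comes from the C4 quinol by O-methylation, with a silyl group put on and taken off the guaiacol. The quinol comes from a spiro cyclic carbonate by excising the C7–O bond and CO2 through a p-quinone methide.
- The spiro carbonate comes from a 4-alkylphenol carrying a C7 tert-butyl carbonate, by iodine(III) dearomatisation that makes the C4–O bond. That phenol comes from Pd α-arylation (C4–C8 bond) followed by dynamic kinetic hydrogenation (sets C8).
- Feature exploited: benzylic C7 is 1,3-related to the quaternary ring carbon C4 (C4–C8–C7). An O–C(=O)–O bridge from C7 to C4 is therefore an unstrained 1,3-dioxan-2-one. The C5–OMe next to C4 biases rotation about C4–C8, so stereocentre C8 chooses the face of C4.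
- Rings: both carbocycles are bought as arenes. The only ring made is the temporary spiro dioxanone (step 9), which is opened again in step 10.

Key step: step 9

Remark on numbering: the ring runs C1 (C–OH, later C=O), C2 (allyl), C3, C4 (bears the side chain), C5 (OMe), C6. The side chain is C8 (CHMe) and C7 (benzylic). Descriptors at C4 and C8 change along the route only because CIP priorities change; the spatial arrangement stays the same.
Remark on the acetal: the 1-ethoxyethyl carbon is a stereocentre of no consequence. Compounds 5, 8, 9 and 11 are epimer mixtures there, and the SMILES leave it undefined.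
Assumption: 4-bromo-3-methoxyphenol is taken as a commercial starting material, so that no bromination is needed once the allyl group is present.

**Step 1**
Reactants: 1 4-bromo-3-methoxyphenol; 2 allyl bromide
Product: 3 4-(allyloxy)-1-bromo-2-methoxybenzene
Conditions: K2CO3, acetone, reflux
Reagents that add atoms: allyl bromide, C=CCBr
Why: Williamson ether synthesis, in which the phenoxide displaces bromide from the unhindered allylic halide by SN2 and no other nucleophilic site is present.

**Step 2**
Reactants: 3 4-(allyloxy)-1-bromo-2-methoxybenzene
Product: 4 2-allyl-4-bromo-5-methoxyphenol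
Conditions: N,N-diethylaniline, 200 °C
Reagents that add atoms: none
Why: Aromatic Claisen rearrangement ([3,3] shift, then tautomerisation), in which the ortho carbon between the two oxygen substituents is shielded by the methoxy methyl group that the neighbouring bromine turns toward it, so the allyl group should go mainly to the open ortho carbon and the minor regioisomer is removed by chromatography.

**Step 3**
Reactants: 4 2-allyl-4-bromo-5-methoxyphenol
Product: 5 1-allyl-5-bromo-2-(1-ethoxyethoxy)-4-methoxybenzene
Conditions: ethyl vinyl ether, PPTS (cat.), CH2Cl2, rt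
Reagents that add atoms: ethyl vinyl ether, C=COCC
Why: Acid-catalysed addition of the phenol to the enol ether gives a mixed acetal that withstands the bases of steps 5 to 7 and later comes off under acid too weak to touch a benzylic carbonate or an aryl silyl ether.

**Step 4**
Reactants: 6 propiovanillone
Product: 7 1-[3-methoxy-4-(triisopropylsilyloxy)phenyl]propan-1-one
Conditions: TIPSCl, imidazole, DMF, rt
Reagents that add atoms: triisopropylsilyl chloride, CC(C)[Si](Cl)(C(C)C)C(C)C
Why: Standard imidazole-promoted silylation of a phenol, with the bulky silyl group chosen to survive phosphate and alkoxide bases and to serve in step 10 as the fluoride-addressable trigger.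

**Step 5**
Reactants: 5 1-allyl-5-bromo-2-(1-ethoxyethoxy)-4-methoxybenzene; 7 1-[3-methoxy-4-(triisopropylsilyloxy)phenyl]propan-1-one
Product: 8 rac-2-[5-allyl-4-(1-ethoxyethoxy)-2-methoxyphenyl]-1-[3-methoxy-4-(triisopropylsilyloxy)phenyl]propan-1-one
Conditions: Pd2(dba)3 (1.5 mol %), Xantphos (3.5 mol %), K3PO4, toluene, 90 °C
Reagents that add atoms: none
Why: Palladium-catalysed ketone α-arylation (Buchwald–Hartwig type) couples the only enolisable position of 7 with the aryl bromide to make the C4–C8 bond, the weak phosphate base spares the silyl ether, the chelating ligand disfavours Heck reaction or double-bond migration at the allyl group, and C8 is formed racemic.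

**Step 6**
Reactants: 8 racemic ketone
Product: 9 (1S,2S)-2-[5-allyl-4-(1-ethoxyethoxy)-2-methoxyphenyl]-1-[3-methoxy-4-(triisopropylsilyloxy)phenyl]propan-1-ol, i.e. (7S,8S)
Conditions: trans-RuCl2[(R)-xylbinap][(R)-daipen] (0.5 mol %), t-BuOK (20 mol %), H2 (10 atm), i-PrOH–THF, 25 °C
Reagents that add atoms: none
Why: Noyori asymmetric hydrogenation under dynamic kinetic resolution, in which alkoxide racemises the doubly activated C8–H faster than reduction, the (R,R)-catalyst should deliver hydride to the carbonyl face that gives (7S) and, as a bulky donor following the Felkin–Anh preference, should consume the (8S)-ketone selectively, this C=O-selective catalyst should leave the terminal alkene alone, and the minor diastereomer that carries the wrong C8 is removed by chromatography.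

**Step 7**
Reactants: 9 (7S,8S)-alcohol; 10 di-tert-butyl dicarbonate
Product: 11 tert-butyl (1S,2S)-2-[5-allyl-4-(1-ethoxyethoxy)-2-methoxyphenyl]-1-[3-methoxy-4-(triisopropylsilyloxy)phenyl]propyl carbonate
Conditions: Boc2O, DMAP (0.3 equiv), Et3N, CH2Cl2, rt
Reagents that add atoms: di-tert-butyl dicarbonate, CC(C)(C)OC(=O)OC(=O)OC(C)(C)C
Why: DMAP-catalysed O-acylation of the only free hydroxyl with the pyrocarbonate, which touches no stereocentre.

**Step 8**
Reactants: 11 acetal-protected carbonate
Product: 12 tert-butyl (1S,2S)-2-(5-allyl-4-hydroxy-2-methoxyphenyl)-1-[3-methoxy-4-(triisopropylsilyloxy)phenyl]propyl carbonate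
Conditions: PPTS (0.1 equiv), MeOH–THF, 0 °C to rt
Reagents that add atoms: none
Why: Mild acid-catalysed transacetalisation, in which the aryl acetal is by far the most acid-labile group, so pyridinium tosylate in methanol should free the phenol without ionising the benzylic carbonate or cleaving the silyl ether.

**Step 9**
Reactants: 12 phenol carbonate
Product: 15 spiro carbonate (4S,5R,6R)-10-allyl-7-methoxy-4-[3-methoxy-4-(triisopropylsilyloxy)phenyl]-5-methyl-1,3-dioxaspiro[5.5]undeca-7,10-diene-2,9-dione, via aryloxy-λ3-iodane 13 (not isolated), via tert-butoxydioxanylium ion 14 (not isolated)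
Conditions: PhI(OAc)2 (1.1 equiv), (CF3)2CHOH–CH2Cl2 (1:1), 0.02 M, −10 to 0 °C
Reagents that add atoms: none
Why: Proposed new method: ligand exchange of the phenol at iodine(III) gives iodane 13, and as iodobenzene departs in the ionising, non-nucleophilic fluoroalcohol the carbonyl oxygen of the C7 tert-butyl carbonate bonds to the electron-poor para carbon C4, after which ion 14 sheds isobutene to leave the neutral cyclic carbonate. Nearest precedents are the hypervalent-iodine spirocyclisations of 4-substituted phenols by pendant carboxylic acids or alcohols, and the cyclisation of tert-butyl carbonates onto halonium ions, activated epoxides or carbocations; what is untested is the union of the two, a carbonate carbonyl as the tethered nucleophile toward an oxidised phenol. The 1,3-dioxan-2-one (C4, C8, C7, O, C, O) closes in a 6-exo-trig spiro mode through a chair in which the C8 methyl and the C7 aryl group are both equatorial for the (7S,8S) isomer. The new stereocentre C4 is controlled by C8: to avoid A(1,3) strain the smallest C8 substituent, hydrogen, lies in the arene plane next to the C5 methoxy group, which places C7 with its carbonate over one face and the methyl group over the other, so oxygen should arrive on the face that gives the C4 arrangement of the target. The step needs para rather than ortho capture, secured because only C4 lies within a six-membered closure, and oxidation of one ring only, secured because the other ring is a silyl ether that cannot bind iodine. Rival processes to be outrun are addition of acetate or solvent, C–C capture by the silyloxyaryl ring and loss of H8 to a quinone methide, hence low temperature, dilution and hexafluoroisopropanol.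

**Step 10**
Reactants: 15 spiro carbonate
Product: 17 (4S)-2-allyl-4-hydroxy-4-[(2R)-1-(4-hydroxy-3-methoxyphenyl)propan-2-yl]-5-methoxycyclohexa-2,5-dien-1-one, via p-quinone methide 16 (not isolated)
Conditions: TBAF (1.1 equiv), NaBH4 (2 equiv), THF–i-PrOH (5:1), −20 to 0 °C; aq NH4Cl
Reagents that add atoms: none
Why: Fluoride frees the phenoxide, which expels the para-benzylic C7–O carbonate by 1,6-elimination to give quinone methide 16, borohydride should add to C7 of this very electrophilic species (1,6-reduction) much faster than to the hindered vinylogous-ester dienone, and the C4 hydrogencarbonate loses CO2 on work-up; this known quinone-methide deoxygenation is preferred to Pd(0), which would ionise the bis-allylic C4–O bond and rearomatise the ring, and to a C7 cation, which the ring enol ether could trap.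

**Step 11**
Reactants: 17 quinol phenol
Product: 18 (4S)-2-allyl-4-hydroxy-5-methoxy-4-{(2R)-1-[3-methoxy-4-(triisopropylsilyloxy)phenyl]propan-2-yl}cyclohexa-2,5-dien-1-one
Conditions: TIPSCl, imidazole, DMF, 0 °C to rt
Reagents that add atoms: triisopropylsilyl chloride, CC(C)[Si](Cl)(C(C)C)C(C)C
Why: Imidazole-promoted silylation is selective for the acidic, unhindered phenol over the tertiary quinol hydroxyl, which must stay free for step 12.

**Step 12**
Reactants: 18 silyl-protected quinol
Product: 19 (4S)-2-allyl-4,5-dimethoxy-4-{(2R)-1-[3-methoxy-4-(triisopropylsilyloxy)phenyl]propan-2-yl}cyclohexa-2,5-dien-1-one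
Conditions: KHMDS (1.05 equiv), THF, −78 °C; MeI, −78 to 0 °C
Reagents that add atoms: iodomethane, CI
Why: Williamson O-methylation, in which the hydroxyl is the only acidic site, its potassium alkoxide is methylated at low temperature before it can add to another dienone, and C4 and C8 are not involved.

**Step 13**
Reactants: 19 silyl ether of the target
Product: 20 (4S)-2-allyl-4-[(2R)-1-(4-hydroxy-3-methoxyphenyl)propan-2-yl]-4,5-dimethoxycyclohexa-2,5-dien-1-one (target)
Conditions: TBAF, AcOH (1:1), THF, 0 °C
Reagents that add atoms: none
Why: Buffered fluoride cleaves the aryl silyl ether, the phenol is stable because no leaving group is left on C7, and acetic acid keeps the medium from turning basic toward the dienone.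

**Compound list**
1 | 4-bromo-3-methoxyphenol | COc1cc(O)ccc1Br | starting material
2 | allyl bromide | C=CCBr | starting material
3 | 4-(allyloxy)-1-bromo-2-methoxybenzene | C=CCOc1ccc(Br)c(OC)c1 | intermediate
4 | 2-allyl-4-bromo-5-methoxyphenol | C=CCc1cc(Br)c(OC)cc1O | intermediate
5 | 1-allyl-5-bromo-2-(1-ethoxyethoxy)-4-methoxybenzene | C=CCc1cc(Br)c(OC)cc1OC(C)OCC | intermediate
6 | propiovanillone | CCC(=O)c1ccc(O)c(OC)c1 | starting material
7 | 1-[3-methoxy-4-(triisopropylsilyloxy)phenyl]propan-1-one | CCC(=O)c1ccc(O[Si](C(C)C)(C(C)C)C(C)C)c(OC)c1 | intermediate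
8 | racemic α-aryl ketone | C=CCc1cc(C(C)C(=O)c2ccc(O[Si](C(C)C)(C(C)C)C(C)C)c(OC)c2)c(OC)cc1OC(C)OCC | intermediate
9 | (7S,8S)-alcohol | C=CCc1cc([C@H](C)[C@H](O)c2ccc(O[Si](C(C)C)(C(C)C)C(C)C)c(OC)c2)c(OC)cc1OC(C)OCC | intermediate
10 | di-tert-butyl dicarbonate | CC(C)(C)OC(=O)OC(=O)OC(C)(C)C | starting material
11 | (7S,8S)-tert-butyl carbonate, acetal-protected | C=CCc1cc([C@H](C)[C@H](OC(=O)OC(C)(C)C)c2ccc(O[Si](C(C)C)(C(C)C)C(C)C)c(OC)c2)c(OC)cc1OC(C)OCC | intermediate
12 | (7S,8S)-phenol tert-butyl carbonate (key-step precursor) | C=CCc1cc([C@H](C)[C@H](OC(=O)OC(C)(C)C)c2ccc(O[Si](C(C)C)(C(C)C)C(C)C)c(OC)c2)c(OC)cc1O | intermediate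
13 | aryloxy(phenyl)-λ3-iodanyl acetate of 12 | C=CCc1cc([C@H](C)[C@H](OC(=O)OC(C)(C)C)c2ccc(O[Si](C(C)C)(C(C)C)C(C)C)c(OC)c2)c(OC)cc1OI(OC(C)=O)c1ccccc1 | intermediate
14 | spiro 2-tert-butoxy-1,3-dioxan-2-ylium acetate | C=CCC1=C[C@@](OC(OC(C)(C)C)=[O+]2)([C@H](C)[C@H]2c3ccc(O[Si](C(C)C)(C(C)C)C(C)C)c(OC)c3)C(OC)=CC1=O.CC(=O)[O-] | intermediate
15 | spiro cyclic carbonate, (4R,7S,8R) in route numbering (key-step product) | C=CCC1=C[C@@](OC(=O)O2)([C@H](C)[C@H]2c3ccc(O[Si](C(C)C)(C(C)C)C(C)C)c(OC)c3)C(OC)=CC1=O | intermediate
16 | p-quinone methide C4 hydrogencarbonate (present as its salt, exocyclic C=C geometry undefined) | C=CCC1=C[C@@](OC(=O)O)([C@H](C)C=C2C=CC(=O)C(OC)=C2)C(OC)=CC1=O | intermediate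
17 | (4S,8R)-quinol with free guaiacol | C=CCC1=C[C@@](O)([C@H](C)Cc2ccc(O)c(OC)c2)C(OC)=CC1=O | intermediate
18 | (4S,8R)-quinol triisopropylsilyl ether | C=CCC1=C[C@@](O)([C@H](C)Cc2ccc(O[Si](C(C)C)(C(C)C)C(C)C)c(OC)c2)C(OC)=CC1=O | intermediate
19 | triisopropylsilyl ether of the target | C=CCC1=C[C@@](OC)([C@H](C)Cc2ccc(O[Si](C(C)C)(C(C)C)C(C)C)c(OC)c2)C(OC)=CC1=O | intermediate
20 | CNP0370214.1 | C=CCC1=C[C@@](OC)([C@H](C)Cc2ccc(O)c(OC)c2)C(OC)=CC1=O | target

**Step count**
- Total step count: 13.
- Longest linear sequence: 12 (steps 1, 2, 3, 5 to 13).

**Steps most likely to fail**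

1. **Step 9.** The activated ring may be captured at C4 by acetate, by solvent or by the electron-rich silyloxyaryl ring before the carbonate carbonyl arrives. Proton loss from C8 may divert material to a quinone methide, or the rotamer bias may give too little facial selectivity.
   - The fallback gives up the tether, uses only known reactions and sets out from 9.
   - Ionic hydrogenation (Et3SiH, CF3CO2H, CH2Cl2, −20 to 0 °C) removes the C7 hydroxyl while the ring is still aromatic. It cleaves the acetal in the same operation, to give 2-allyl-5-methoxy-4-{(2R)-1-[3-methoxy-4-(triisopropylsilyloxy)phenyl]propan-2-yl}phenol F1.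
   - Intermolecular dearomatisation with PhI(OAc)2 in methanol at 0 °C then places methoxy on C4. It should give 19 together with the C4 epimer of 19 F2, which chromatography has to remove.
   - The route is rejoined at 19, and steps 7 to 12 are dropped.

2. **Step 10.** Borohydride may over-reduce the dienone. The quinone methide may tautomerise to a propenylphenol with loss of the C8 configuration, or the 1,6-elimination may be sluggish.
   - The fallback replaces the quinone-methide pathway by a cationic one and sets out from 15.
   - The conditions are Et3SiH (5 equiv) and BF3·OEt2 (3 equiv) in CH2Cl2 at −78 to −40 °C, an ionic hydrogenation of the silyloxy-stabilised benzylic C7–O bond.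
   - The excess Lewis acid is meant to tie up the vinylogous-ester carbonyl, so that C6 and the C5 methoxy oxygen are poor traps for the C7 cation.
   - CO2 is lost on work-up and the silyl ether stays on, so the route is rejoined directly at 18 and step 11 is dropped. No compound outside the list is made (F0).

3. **Step 6.** Racemisation may be too slow relative to reduction, enantio- or diastereoselection may be insufficient on this ortho-methoxy-substituted substrate, or ruthenium hydride may migrate or saturate the allyl double bond.
   - The fallback separates relative from absolute control and sets out from 8.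
   - Felkin–Anh-controlled reduction with L-Selectride (THF, −78 °C) should give the racemic (1S*,2S*)-alcohol F3.
   - Acylative kinetic resolution follows, with isobutyric anhydride, i-Pr2NEt and the enantiomer of benzotetramisole that acylates the (1R,2R)-alcohol.
   - This converts the unwanted enantiomer into the (1R,2R)-isobutyrate F4 and leaves 9, where the route is rejoined after chromatography.

**Further compounds**
F1 | step 9 | 2-allyl-5-methoxy-4-{(2R)-1-[3-methoxy-4-(triisopropylsilyloxy)phenyl]propan-2-yl}phenol | C=CCc1cc([C@H](C)Cc2ccc(O[Si](C(C)C)(C(C)C)C(C)C)c(OC)c2)c(OC)cc1O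
F2 | step 9 | C4 epimer of 19, (4R,8R) | C=CCC1=C[C@](OC)([C@H](C)Cc2ccc(O[Si](C(C)C)(C(C)C)C(C)C)c(OC)c2)C(OC)=CC1=O
F0 | step 10 | none | none
F3 | step 6 | racemic (1S*,2S*)-alcohol (9 plus its enantiomer) | C=CCc1cc([C@H](C)[C@H](O)c2ccc(O[Si](C(C)C)(C(C)C)C(C)C)c(OC)c2)c(OC)cc1OC(C)OCC.C=CCc1cc([C@@H](C)[C@@H](O)c2ccc(O[Si](C(C)C)(C(C)C)C(C)C)c(OC)c2)c(OC)cc1OC(C)OCC
F4 | step 6 | (1R,2R)-isobutyrate of the enantiomer of 9 | C=CCc1cc([C@@H](C)[C@@H](OC(=O)C(C)C)c2ccc(O[Si](C(C)C)(C(C)C)C(C)C)c(OC)c2)c(OC)cc1OC(C)OCC
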